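## Retrosynthetic overview
1. Hansfordiol D comes from global acid deprotection of its bis-MOM/TBS ether. That ether comes from an (E)-aryl enone carrying the full C17 chain, by saturating the enone C=C and then reducing the C3' ketone to CH2.
2. Key disconnection C1'–C2': a crossed aldol addition and dehydration. It joins 3,5-bis(methoxymethoxy)benzaldehyde (fragment A) to the kinetic methyl enolate of a C16 methyl ketone (fragment B). Fragment B already holds the Z,Z-skipped diene and the silylated S carbinol.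
3. Fragment B comes from double cis-semihydrogenation of a 1,4-diyne. The diyne comes from copper-mediated C9'–C10' coupling of a propargylic bromide (C10'–C17') with a ketal-protected terminal alkyne (C2'–C9').
4. The bromide comes from (S)-propylene oxide (sole source of chirality) by butenyl Grignard opening, ozonolysis, alkyne homologation and hydroxymethylation. The alkyne comes from 6-chlorohexan-2-one and acetylide.
5. Rings: none is formed. The only ring (ring A, the resorcinol) is bought intact as 3,5-dihydroxybenzaldehyde.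

Assumption: the side chain is numbered C1' (benzylic) to C17' (methyl). The given SMILES reads as 16'S, 8'Z, 11'Z, and that compound is made.

## Route

Step 1
Reactants: 1 (S)-propylene oxide; 2 but-3-en-1-ylmagnesium bromide (sold as a THF solution)
Product: 3 (S)-hept-6-en-2-ol
Conditions: CuI (10 mol %), THF, −30 → 0 °C
Reagents that add atoms: none
Why: Copper-catalysed Grignard opening of a terminal epoxide is an SN2 attack at the unhindered CH2 terminus, so the C–O bond at the stereocentre is never touched and the S configuration of 1 becomes C16' of the target.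

Step 2
Reactants: 3 (S)-hept-6-en-2-ol
Product: 4 (S)-tert-butyl(hept-6-en-2-yloxy)dimethylsilane
Conditions: TBSCl, imidazole, DMF, rt
Reagents that add atoms: tert-butyldimethylsilyl chloride, CC(C)(C)[Si](C)(C)Cl
Why: Imidazole-promoted silylation (Corey protocol) of an unhindered secondary alcohol is near-quantitative, leaves the stereocentre alone and gives an ether that survives every basic, organometallic and reducing step ahead.

Step 3
Reactants: 4 (S)-tert-butyl(hept-6-en-2-yloxy)dimethylsilane
Product: 6 (S)-5-[(tert-butyldimethylsilyl)oxy]hexanal, via secondary ozonide 5 (not isolated)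
Conditions: O3, CH2Cl2, −78 °C; then PPh3, −78 °C → rt
Reagents that add atoms: ozone, [O-][O+]=O
Why: Ozonolysis (Criegee mechanism) with reductive PPh3 work-up cleaves the only C=C bond to the aldehyde without over-oxidation, and the silyl ether and the remote stereocentre are inert.

Step 4
Reactants: 6 (S)-5-[(tert-butyldimethylsilyl)oxy]hexanal
Product: 7 (S)-tert-butyl(hept-6-yn-2-yloxy)dimethylsilane
Conditions: MeC(O)C(N2)P(O)(OMe)2, K2CO3, MeOH, 0 °C → rt
Reagents that add atoms: dimethyl (1-diazo-2-oxopropyl)phosphonate, CC(=O)C(=[N+]=[N-])P(=O)(OC)OC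
Why: The Ohira–Bestmann modification of the Seyferth–Gilbert homologation turns an aldehyde into the one-carbon-longer terminal alkyne under mild K2CO3/MeOH conditions that a TBS ether tolerates, and the aldehyde has no α-stereocentre to lose.

Step 5
Reactants: 7 (S)-tert-butyl(hept-6-yn-2-yloxy)dimethylsilane
Product: 9 (S)-7-[(tert-butyldimethylsilyl)oxy]oct-2-yn-1-ol, via lithium acetylide 8 (not isolated)
Conditions: n-BuLi, THF, −78 °C; then (CH2O)n, −78 °C → rt
Reagents that add atoms: paraformaldehyde (reacts as formaldehyde), C=O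
Why: Deprotonation of the terminal alkyne and 1,2-addition of the acetylide to formaldehyde is a standard hydroxymethylation that installs C10' as a propargylic alcohol.

Step 6
Reactants: 9 (S)-7-[(tert-butyldimethylsilyl)oxy]oct-2-yn-1-ol
Product: 10 (S)-[(8-bromooct-6-yn-2-yl)oxy](tert-butyl)dimethylsilane
Conditions: CBr4, PPh3, CH2Cl2, 0 °C
Reagents that add atoms: carbon tetrabromide, BrC(Br)(Br)Br
Why: The Appel reaction converts a primary propargylic alcohol into the bromide by SN2 displacement of the oxyphosphonium group under neutral conditions that leave the TBS ether alone.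

Step 7
Reactants: 11 6-chlorohexan-2-one
Product: 12 2-(4-chlorobutyl)-2-methyl-1,3-dioxolane
Conditions: HOCH2CH2OH, p-TsOH·H2O (cat.), toluene, reflux (Dean–Stark)
Reagents that add atoms: ethylene glycol, OCCO
Why: Acid-catalysed ketalisation with azeotropic water removal goes to completion and masks the ketone against the acetylide, the carbonate base and the borohydride-derived catalyst used later.

Step 8
Reactants: 12 2-(4-chlorobutyl)-2-methyl-1,3-dioxolane
Product: 13 2-(hex-5-yn-1-yl)-2-methyl-1,3-dioxolane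
Conditions: LiC≡CH·H2NCH2CH2NH2, DMSO, rt
Reagents that add atoms: lithium acetylide–ethylenediamine complex, [Li]C#C.NCCN
Why: SN2 alkylation of lithium acetylide in DMSO works well on unhindered primary chlorides, the ethylenediamine complex suppresses dialkylation, and the dioxolane is inert to base.

Step 9
Reactants: 10 (S)-[(8-bromooct-6-yn-2-yl)oxy](tert-butyl)dimethylsilane; 13 2-(hex-5-yn-1-yl)-2-methyl-1,3-dioxolane
Product: 16 (S)-tert-butyldimethyl{[14-(2-methyl-1,3-dioxolan-2-yl)tetradeca-6,9-diyn-2-yl]oxy}silane, via propargylic iodide 14 (not isolated), via copper acetylide 15 (not isolated)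
Conditions: CuI (1 equiv), NaI (1 equiv), K2CO3 (1 equiv), DMF, rt, Ar
Reagents that add atoms: none
Why: Copper-mediated propargyl–alkynyl cross-coupling (in situ Finkelstein exchange plus copper acetylide formation under weak carbonate base) forms the C9'–C10' bond by SN2 substitution without isomerising the base-sensitive 1,4-diyne to an allene.

Step 10
Reactants: 16 (S)-tert-butyldimethyl{[14-(2-methyl-1,3-dioxolan-2-yl)tetradeca-6,9-diyn-2-yl]oxy}silane
Product: 17 tert-butyldimethyl{[(2S,6Z,9Z)-14-(2-methyl-1,3-dioxolan-2-yl)tetradeca-6,9-dien-2-yl]oxy}silane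
Conditions: H2 (1 atm), Ni(OAc)2·4H2O (25 mol %), NaBH4 (25 mol %), H2NCH2CH2NH2, EtOH, rt, stopped after 2 equiv H2
Reagents that add atoms: none
Why: Brown semihydrogenation over ethylenediamine-poisoned Ni2B (formed from Ni(OAc)2·4H2O and NaBH4) delivers H2 syn to each adsorbed alkyne and then releases the alkene, so both triple bonds become Z double bonds if uptake is stopped at two equivalents.

Step 11
Reactants: 17 tert-butyldimethyl{[(2S,6Z,9Z)-14-(2-methyl-1,3-dioxolan-2-yl)tetradeca-6,9-dien-2-yl]oxy}silane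
Product: 18 (7Z,10Z,15S)-15-[(tert-butyldimethylsilyl)oxy]hexadeca-7,10-dien-2-one
Conditions: PPTS (20 mol %), acetone/H2O 9:1, reflux
Reagents that add atoms: water, O
Why: PPTS-catalysed hydrolysis of a dialkyl ketone dioxolane in wet acetone is much faster than cleavage of a secondary TBS ether and is too mild to move or isomerise the skipped diene.

Step 12
Reactants: 19 3,5-dihydroxybenzaldehyde
Product: 20 3,5-bis(methoxymethoxy)benzaldehyde
Conditions: MOMCl (2.6 equiv), i-Pr2NEt (3 equiv), CH2Cl2, 0 °C → rt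
Reagents that add atoms: chloromethyl methyl ether, COCCl
Why: Williamson-type O-alkylation of the two acidic phenols with the highly reactive MOMCl gives acetal ethers that are stable to strong base, hydride and copper reagents yet come off with dilute acid at the end.

Step 13
Reactants: 18 (7Z,10Z,15S)-15-[(tert-butyldimethylsilyl)oxy]hexadeca-7,10-dien-2-one; 20 3,5-bis(methoxymethoxy)benzaldehyde
Product: 22 (8Z,11Z,16S)-1-[3,5-bis(methoxymethoxy)phenyl]-16-[(tert-butyldimethylsilyl)oxy]-1-hydroxyheptadeca-8,11-dien-3-one (both C1 epimers), via lithium enolate 21 (not isolated)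
Conditions: LiN(i-Pr)2 (1.05 equiv), THF, −78 °C, 45 min; then 20 (1.2 equiv), −78 °C, quenched cold
Reagents that add atoms: none
Why: In this directed crossed aldol addition, kinetic deprotonation by LiN(i-Pr)2 at −78 °C takes a methyl proton of 18, the non-enolisable aldehyde 20 can act only as acceptor, and the new C1' carbinol centre forms as an epimer mixture that does not matter because step 14 destroys it.

Step 14
Reactants: 22 (8Z,11Z,16S)-1-[3,5-bis(methoxymethoxy)phenyl]-16-[(tert-butyldimethylsilyl)oxy]-1-hydroxyheptadeca-8,11-dien-3-one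
Product: 24 (1E,8Z,11Z,16S)-1-[3,5-bis(methoxymethoxy)phenyl]-16-[(tert-butyldimethylsilyl)oxy]heptadeca-1,8,11-trien-3-one, via benzylic mesylate 23 (not isolated)
Conditions: MsCl (1.5 equiv), Et3N (4 equiv), CH2Cl2, 0 °C → rt
Reagents that add atoms: none
Why: Mesylation of the benzylic β-hydroxy ketone followed by E1cB elimination with excess Et3N completes the aldol condensation and gives the conjugated, thermodynamically favoured E-enone.

Step 15
Reactants: 24 (1E,8Z,11Z,16S)-1-[3,5-bis(methoxymethoxy)phenyl]-16-[(tert-butyldimethylsilyl)oxy]heptadeca-1,8,11-trien-3-one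
Product: 26 (8Z,11Z,16S)-1-[3,5-bis(methoxymethoxy)phenyl]-16-[(tert-butyldimethylsilyl)oxy]heptadeca-8,11-dien-3-one, via copper enolate 25 (not isolated)
Conditions: [(Ph3P)CuH]6 (0.4 equiv), H2O (5 equiv), degassed toluene, rt
Reagents that add atoms: none
Why: Copper hydride conjugate reduction (Stryker reduction) adds hydride only to the β-carbon of the polarised enone, water protonates the copper enolate, and the isolated Z-alkenes, acetals and silyl ether are not touched.

Step 16
Reactants: 26 (8Z,11Z,16S)-1-[3,5-bis(methoxymethoxy)phenyl]-16-[(tert-butyldimethylsilyl)oxy]heptadeca-8,11-dien-3-one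
Product: 27 N'-tosylhydrazone of 26 (C=N isomer mixture)
Conditions: TsNHNH2 (1.2 equiv), MeOH, rt → 40 °C
Reagents that add atoms: p-toluenesulfonyl hydrazide, Cc1ccc(cc1)S(=O)(=O)NN
Why: Hydrazone condensation of an unhindered dialkyl ketone with tosylhydrazide is fast and needs no added acid, so the MOM and TBS groups survive.

Step 17
Reactants: 27 N'-tosylhydrazone of 26
Product: 30 tert-butyl({(2S,6Z,9Z)-17-[3,5-bis(methoxymethoxy)phenyl]heptadeca-6,9-dien-2-yl}oxy)dimethylsilane, via N-boryl hydrazide 28 (not isolated), via alkyl diazene 29 (not isolated)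
Conditions: catecholborane (2 equiv), CHCl3, −10 → 0 °C; then NaOAc·3H2O (3 equiv), reflux
Reagents that add atoms: none
Why: In this Caglioti-type deoxygenation (Kabalka variant), catecholborane reduces the C=N bond, acetate triggers loss of sulfinate, and the diazene loses N2 to leave CH2 under near-neutral, non-radical conditions that neither hydroborate nor isomerise the skipped diene.

Step 18
Reactants: 30 tert-butyl({(2S,6Z,9Z)-17-[3,5-bis(methoxymethoxy)phenyl]heptadeca-6,9-dien-2-yl}oxy)dimethylsilane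
Product: 31 Hansfordiol D, 5-[(8Z,11Z,16S)-16-hydroxyheptadeca-8,11-dien-1-yl]benzene-1,3-diol
Conditions: HCl (1.25 M in MeOH), 0 → 35 °C, Ar
Reagents that add atoms: none
Why: Acid-catalysed acetal exchange and desilylation in methanol remove both MOM ethers and the TBS ether in one operation, while the isolated Z-alkenes and the secondary carbinol centre do not ionise under these conditions, so the S,Z,Z target is released unchanged.

## Compound list
1 | (S)-propylene oxide | C[C@H]1CO1 | starting material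
2 | but-3-en-1-ylmagnesium bromide | C=CCC[Mg]Br | starting material
3 | (S)-hept-6-en-2-ol | C[C@H](O)CCCC=C | intermediate
4 | (S)-tert-butyl(hept-6-en-2-yloxy)dimethylsilane | C[C@H](O[Si](C)(C)C(C)(C)C)CCCC=C | intermediate
5 | secondary ozonide, 3-{(4S)-4-[(tert-butyldimethylsilyl)oxy]pentyl}-1,2,4-trioxolane (formed in the flask) | C[C@H](O[Si](C)(C)C(C)(C)C)CCCC1OCOO1 | intermediate
6 | (S)-5-[(tert-butyldimethylsilyl)oxy]hexanal | C[C@H](O[Si](C)(C)C(C)(C)C)CCCC=O | intermediate
7 | (S)-tert-butyl(hept-6-yn-2-yloxy)dimethylsilane | C[C@H](O[Si](C)(C)C(C)(C)C)CCCC#C | intermediate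
8 | lithium acetylide of 7 (formed in the flask) | C[C@H](O[Si](C)(C)C(C)(C)C)CCCC#C[Li] | intermediate
9 | (S)-7-[(tert-butyldimethylsilyl)oxy]oct-2-yn-1-ol | C[C@H](O[Si](C)(C)C(C)(C)C)CCCC#CCO | intermediate
10 | (S)-[(8-bromooct-6-yn-2-yl)oxy](tert-butyl)dimethylsilane | C[C@H](O[Si](C)(C)C(C)(C)C)CCCC#CCBr | intermediate
11 | 6-chlorohexan-2-one | CC(=O)CCCCCl | starting material
12 | 2-(4-chlorobutyl)-2-methyl-1,3-dioxolane | CC1(CCCCCl)OCCO1 | intermediate
13 | 2-(hex-5-yn-1-yl)-2-methyl-1,3-dioxolane | CC1(CCCCC#C)OCCO1 | intermediate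
14 | (S)-tert-butyl[(8-iodooct-6-yn-2-yl)oxy]dimethylsilane (formed in the flask) | C[C@H](O[Si](C)(C)C(C)(C)C)CCCC#CCI | intermediate
15 | copper acetylide of 13 (formed in the flask) | CC1(CCCCC#C[Cu])OCCO1 | intermediate
16 | (S)-tert-butyldimethyl{[14-(2-methyl-1,3-dioxolan-2-yl)tetradeca-6,9-diyn-2-yl]oxy}silane | CC1(CCCCC#CCC#CCCC[C@H](C)O[Si](C)(C)C(C)(C)C)OCCO1 | intermediate
17 | tert-butyldimethyl{[(2S,6Z,9Z)-14-(2-methyl-1,3-dioxolan-2-yl)tetradeca-6,9-dien-2-yl]oxy}silane | CC1(CCCC/C=C\C/C=C\CCC[C@H](C)O[Si](C)(C)C(C)(C)C)OCCO1 | intermediate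
18 | (7Z,10Z,15S)-15-[(tert-butyldimethylsilyl)oxy]hexadeca-7,10-dien-2-one | CC(=O)CCCC/C=C\C/C=C\CCC[C@H](C)O[Si](C)(C)C(C)(C)C | intermediate
19 | 3,5-dihydroxybenzaldehyde | O=Cc1cc(O)cc(O)c1 | starting material
20 | 3,5-bis(methoxymethoxy)benzaldehyde | COCOc1cc(C=O)cc(OCOC)c1 | intermediate
21 | terminal (C1=C2) lithium enolate of 18 (formed in the flask) | [Li]OC(=C)CCCC/C=C\C/C=C\CCC[C@H](C)O[Si](C)(C)C(C)(C)C | intermediate
22 | (8Z,11Z,16S)-1-[3,5-bis(methoxymethoxy)phenyl]-16-[(tert-butyldimethylsilyl)oxy]-1-hydroxyheptadeca-8,11-dien-3-one, both C1 epimers | COCOc1cc(C(O)CC(=O)CCCC/C=C\C/C=C\CCC[C@H](C)O[Si](C)(C)C(C)(C)C)cc(OCOC)c1 | intermediate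
23 | C1 methanesulfonate of 22 (formed in the flask) | COCOc1cc(C(OS(C)(=O)=O)CC(=O)CCCC/C=C\C/C=C\CCC[C@H](C)O[Si](C)(C)C(C)(C)C)cc(OCOC)c1 | intermediate
24 | (1E,8Z,11Z,16S)-1-[3,5-bis(methoxymethoxy)phenyl]-16-[(tert-butyldimethylsilyl)oxy]heptadeca-1,8,11-trien-3-one | COCOc1cc(/C=C/C(=O)CCCC/C=C\C/C=C\CCC[C@H](C)O[Si](C)(C)C(C)(C)C)cc(OCOC)c1 | intermediate
25 | copper enolate (C2=C3) from hydride addition to 24 (formed in the flask) | COCOc1cc(CC=C(O[Cu])CCCC/C=C\C/C=C\CCC[C@H](C)O[Si](C)(C)C(C)(C)C)cc(OCOC)c1 | intermediate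
26 | (8Z,11Z,16S)-1-[3,5-bis(methoxymethoxy)phenyl]-16-[(tert-butyldimethylsilyl)oxy]heptadeca-8,11-dien-3-one | COCOc1cc(CCC(=O)CCCC/C=C\C/C=C\CCC[C@H](C)O[Si](C)(C)C(C)(C)C)cc(OCOC)c1 | intermediate
27 | N'-tosylhydrazone of 26 | COCOc1cc(CCC(=NNS(=O)(=O)c2ccc(C)cc2)CCCC/C=C\C/C=C\CCC[C@H](C)O[Si](C)(C)C(C)(C)C)cc(OCOC)c1 | intermediate
28 | N-(1,3,2-benzodioxaborol-2-yl)-N'-tosylhydrazine from C=N reduction of 27 (formed in the flask) | COCOc1cc(CCC(N(B2Oc3ccccc3O2)NS(=O)(=O)c2ccc(C)cc2)CCCC/C=C\C/C=C\CCC[C@H](C)O[Si](C)(C)C(C)(C)C)cc(OCOC)c1 | intermediate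
29 | C3 alkyl diazene (formed in the flask) | COCOc1cc(CCC(N=N)CCCC/C=C\C/C=C\CCC[C@H](C)O[Si](C)(C)C(C)(C)C)cc(OCOC)c1 | intermediate
30 | tert-butyl({(2S,6Z,9Z)-17-[3,5-bis(methoxymethoxy)phenyl]heptadeca-6,9-dien-2-yl}oxy)dimethylsilane | COCOc1cc(CCCCCCC/C=C\C/C=C\CCC[C@H](C)O[Si](C)(C)C(C)(C)C)cc(OCOC)c1 | intermediate
31 | Hansfordiol D, 5-[(8Z,11Z,16S)-16-hydroxyheptadeca-8,11-dien-1-yl]benzene-1,3-diol | C[C@H](O)CCC/C=C\C/C=C\CCCCCCCc1cc(O)cc(O)c1 | target

## Totals and risks
Total step count: 18.
Longest linear sequence: 15 steps (steps 1–6, 9–11, 13–18).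

**Risk 1, step 10 (double semihydrogenation of the skipped diyne).**
- Over-reduction or a stalled enyne would give mixtures that are hard to separate.
- The fallback sets the two Z-alkenes one at a time and closes C11'=C12' by a Wittig olefination.
- It sets out from alkyne 13, uses aldehyde 6 from step 3, and comes back at 17. Steps 4–6 and 9 are then not needed.
- Compound 13 is lithiated (n-BuLi, THF/DMPU, −78 °C) to its lithium acetylide F1. This opens ethylene oxide to give 8-(2-methyl-1,3-dioxolan-2-yl)oct-3-yn-1-ol F2.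
- The single isolated alkyne is hydrogenated over Pd/CaCO3 poisoned with Pb(OAc)2, with quinoline, to (Z)-8-(2-methyl-1,3-dioxolan-2-yl)oct-3-en-1-ol F3.
- I2, PPh3 and imidazole give 2-[(5Z)-8-iodooct-5-en-1-yl]-2-methyl-1,3-dioxolane F4.
- PPh3 in refluxing MeCN (NaHCO3 buffer) gives [(3Z)-8-(2-methyl-1,3-dioxolan-2-yl)oct-3-en-1-yl]triphenylphosphonium iodide F5.
- NaN(SiMe3)2 in THF at −78 °C gives the non-stabilised ylide F6. It reacts with aldehyde 6 under salt-free kinetic control to give the Z,Z-diene 17.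

**Risk 2, step 13 (regiochemistry of kinetic enolisation, retro-aldol on warming).**
- The fallback replaces the stoichiometric kinetic lithium enolate by catalytic enamine activation under thermodynamic control.
- It sets out from 18 and 20 and comes back at 24, merging steps 13 and 14.
- With pyrrolidine and AcOH (0.5 equiv each) in THF at rt to 40 °C, ketone 18 forms the less substituted pyrrolidine enamine F7.
- The enamine adds reversibly to 20, giving 22 in the flask.
- Only the methyl-side adduct can lose water to a conjugated aryl enone, so the equilibria drain into the linear E-enone 24 (Claisen–Schmidt-type condensation).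

**Risk 3, step 17 (incomplete hydrazone reduction or alkene by-products from the diazene).**
- The fallback replaces the hydrazone chemistry by hydride displacement of a sulfonate.
- It sets out from ketone 26 and comes back at 30. Step 16 is then not needed.
- NaBH4 in MeOH at 0 °C gives the C3 alcohol F8 as an epimer mixture.
- MsCl and Et3N in CH2Cl2 at 0 °C give the C3 methanesulfonate F9.
- LiEt3BH in THF (0 °C → rt) displaces the unhindered acyclic secondary mesylate by SN2 to give 30. The alkenes, MOM ethers and TBS ether are inert.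

## Further compounds
F1 | step 10 | lithium acetylide of 13 | CC1(CCCCC#C[Li])OCCO1
F2 | step 10 | 8-(2-methyl-1,3-dioxolan-2-yl)oct-3-yn-1-ol | CC1(CCCCC#CCCO)OCCO1
F3 | step 10 | (Z)-8-(2-methyl-1,3-dioxolan-2-yl)oct-3-en-1-ol | CC1(CCCC/C=C\CCO)OCCO1
F4 | step 10 | 2-[(5Z)-8-iodooct-5-en-1-yl]-2-methyl-1,3-dioxolane | CC1(CCCC/C=C\CCI)OCCO1
F5 | step 10 | [(3Z)-8-(2-methyl-1,3-dioxolan-2-yl)oct-3-en-1-yl]triphenylphosphonium iodide | CC1(CCCC/C=C\CC[P+](c2ccccc2)(c2ccccc2)c2ccccc2)OCCO1.[I-]
F6 | step 10 | ylide from F5 | CC1(CCCC/C=C\CC=P(c2ccccc2)(c2ccccc2)c2ccccc2)OCCO1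
F7 | step 13 | terminal pyrrolidine enamine of 18 | C=C(N1CCCC1)CCCC/C=C\C/C=C\CCC[C@H](C)O[Si](C)(C)C(C)(C)C
F8 | step 17 | (8Z,11Z,16S)-1-[3,5-bis(methoxymethoxy)phenyl]-16-[(tert-butyldimethylsilyl)oxy]heptadeca-8,11-dien-3-ol, both C3 epimers | COCOc1cc(CCC(O)CCCC/C=C\C/C=C\CCC[C@H](C)O[Si](C)(C)C(C)(C)C)cc(OCOC)c1
F9 | step 17 | C3 methanesulfonate of F8 | COCOc1cc(CCC(OS(C)(=O)=O)CCCC/C=C\C/C=C\CCC[C@H](C)O[Si](C)(C)C(C)(C)C)cc(OCOC)c1
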